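Ring C is cut at C3–C4 and O1–C2, leaving a fully substituted ring A salicylaldehyde and a 4-silyloxystyrene. The key step exploits the O5 and O7 donors of ring A. They make the C4 carbonyl oxygen basic and spread positive charge from C4, so O1–C8a–C4a–C4 acts as a 1-oxadiene once a chiral phosphoric acid relays the O1 proton to the C4 oxygen. One [4+2] event forms both bonds, closes ring C and sets C2; the C4 carbinol is then oxidised. The precursor has a single unprotected phenol, O1. O5, O7 and O4' all carry tert-butyldimethylsilyl (TBS) groups, which tolerate the acid catalyst and fall together under weakly acidic fluoride.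

Key step: step 9

Numbering: flavanone numbering is used for ring A atoms in all intermediates (formyl carbon = C4, its ring carbon = C4a, methyl-bearing carbon = C8, prenyl-bearing carbon = C6).

Assumption: the sense of induction cannot be predicted for this new reaction; TRIP is defined as the enantiomer with which the 2S series is formed.

**Step 1**
Reactants: 1 2,4,6-trihydroxytoluene
Product: 3 2,4,6-trihydroxy-3-methylbenzaldehyde, via iminium chloride 2 (not isolated)
Conditions: POCl3 (1.05 equiv), DMF, EtOAc, 0 °C → rt; then H2O, 50 °C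
Reagents that add atoms: N,N-dimethylformamide CN(C)C=O; water O
Why: Vilsmeier–Haack formylation of a phloroglucinol, in which the two open ring positions of 1 are equivalent so only one monoaldehyde can form, and the iminium group of 2 deactivates the ring against a second attack.

**Step 2**
Reactants: 3 2,4,6-trihydroxy-3-methylbenzaldehyde; 4 3-chloro-3-methylbut-1-yne
Product: 5 2,6-dihydroxy-3-methyl-4-[(2-methylbut-3-yn-2-yl)oxy]benzaldehyde
Conditions: DBU (1.2 equiv), CuCl2·2H2O (1 mol %), MeCN, 0 °C
Reagents that add atoms: none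
Why: Copper-catalysed propargylic etherification through a copper allenylidene, in which the O7 phenol para to the formyl group is the most acidic and the only one not engaged with the carbonyl, so one equivalent of base and electrophile should alkylate it alone.

**Step 3**
Reactants: 5 2,6-dihydroxy-3-methyl-4-[(2-methylbut-3-yn-2-yl)oxy]benzaldehyde
Product: 6 6-[(tert-butyldimethylsilyl)oxy]-2-hydroxy-3-methyl-4-[(2-methylbut-3-yn-2-yl)oxy]benzaldehyde
Conditions: TBSCl (1.05 equiv), imidazole, CH2Cl2–DMF, −10 → 0 °C
Reagents that add atoms: tert-butyldimethylsilyl chloride CC(C)(C)[Si](C)(C)Cl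
Why: Site-selective phenol silylation carried out while C6 still bears hydrogen, so that O5–H (neighbours formyl and C6–H) is clearly more accessible than O1–H, which the C8 methyl group presses into the stronger chelate, the same bias that leaves the methyl-flanked hydroxyl free in partial alkylations of 3-methylphloroglucinol carbonyl compounds.

**Step 4**
Reactants: 6 6-[(tert-butyldimethylsilyl)oxy]-2-hydroxy-3-methyl-4-[(2-methylbut-3-yn-2-yl)oxy]benzaldehyde
Product: 7 6-[(tert-butyldimethylsilyl)oxy]-2-hydroxy-3-methyl-4-[(2-methylbut-3-en-2-yl)oxy]benzaldehyde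
Conditions: H2 (1 atm), Pd/CaCO3 poisoned with Pb(OAc)2, quinoline, EtOAc, rt
Reagents that add atoms: none
Why: Lindlar semi-hydrogenation of a terminal alkyne, which stops at the vinyl stage on the poisoned palladium surface and leaves the aldehyde, the tertiary ether and the aryl silyl ether untouched.

**Step 5**
Reactants: 7 6-[(tert-butyldimethylsilyl)oxy]-2-hydroxy-3-methyl-4-[(2-methylbut-3-en-2-yl)oxy]benzaldehyde
Product: 9 6-[(tert-butyldimethylsilyl)oxy]-2,4-dihydroxy-3-methyl-5-(3-methylbut-2-en-1-yl)benzaldehyde, via ortho-dienone 8 (not isolated)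
Conditions: PhMe, 110 °C (sealed tube)
Reagents that add atoms: none
Why: Aromatic Claisen rearrangement, in which the [3,3] shift inverts the tertiary allyl unit and delivers a linear prenyl group to C6, the only ortho position bearing hydrogen (a shift to the methyl-bearing C8 is reversible and unproductive), after which dienone 8 rearomatises by tautomerisation.

**Step 6**
Reactants: 9 6-[(tert-butyldimethylsilyl)oxy]-2,4-dihydroxy-3-methyl-5-(3-methylbut-2-en-1-yl)benzaldehyde
Product: 10 4,6-bis[(tert-butyldimethylsilyl)oxy]-2-hydroxy-3-methyl-5-(3-methylbut-2-en-1-yl)benzaldehyde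
Conditions: TBSCl (1.1 equiv), imidazole, DMF, 0 °C → rt
Reagents that add atoms: tert-butyldimethylsilyl chloride CC(C)(C)[Si](C)(C)Cl
Why: Chemoselective silylation of the non-chelated and more acidic O7 phenol, while O1–H, now the sole partner of the formyl oxygen and shielded by the C8 methyl group, should stay free with limited reagent.

**Step 7**
Reactants: 11 4-acetoxystyrene
Product: 12 4-vinylphenol
Conditions: K2CO3 (10 mol %), MeOH, 0 °C → rt
Reagents that add atoms: none
Why: Base-catalysed transesterification of an aryl acetate, fast under mild conditions, with the polymerisation-prone phenol taken on at once as a crude solution.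

**Step 8**
Reactants: 12 4-vinylphenol
Product: 13 tert-butyldimethyl(4-vinylphenoxy)silane
Conditions: TBSCl, imidazole, CH2Cl2, 0 °C → rt
Reagents that add atoms: tert-butyldimethylsilyl chloride CC(C)(C)[Si](C)(C)Cl
Why: Standard silylation of an unhindered phenol, giving a storable, electron-rich styrene with no acidic proton.

**Step 9**
Reactants: 10 4,6-bis[(tert-butyldimethylsilyl)oxy]-2-hydroxy-3-methyl-5-(3-methylbut-2-en-1-yl)benzaldehyde; 13 tert-butyldimethyl(4-vinylphenoxy)silane
Product: 15 (2S,4S)-5,7-bis[(tert-butyldimethylsilyl)oxy]-2-{4-[(tert-butyldimethylsilyl)oxy]phenyl}-8-methyl-6-(3-methylbut-2-en-1-yl)chroman-4-ol (2,4-cis), via hydroxy ortho-quinone methide 14 (not isolated)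
Conditions: TRIP [3,3'-bis(2,4,6-triisopropylphenyl)-1,1'-binaphthyl-2,2'-diyl hydrogen phosphate] (10 mol %, the enantiomer that gives (2S,4S)-15), 13 (3 equiv), PhMe, 0 °C → rt; Et3N quench
Reagents that add atoms: none
Why: Proposed new method: the phosphoric acid bridges O1–H and the C4 carbonyl oxygen and relays the proton, so that 10 reacts as the hydroxy ortho-quinone methide 14, whose protonated form is a C4 cation delocalised onto O5, O7 and O1 of ring A and is held to the chiral phosphate by two hydrogen bonds. The CH2 terminus of 13 bonds to C4 while O1 collapses on the developing 4-silyloxybenzylic cation at C2, an asynchronous inverse-demand oxa-[4+2] cycloaddition that closes the six-membered ring C in one event. The closest known reaction types are the racemic acid-promoted cycloaddition of salicylaldehyde-derived alkoxy ortho-quinone methides with styrenes, which gives 2,4-cis-4-alkoxyflavans, and the phosphoric acid catalysed cycloadditions of ortho-quinone methides released from ortho-hydroxybenzyl alcohols. C2 is controlled by the 3,3'-aryl pocket of the catalyst, which leaves one face of the doubly bound oxadiene open, in combination with the endo placement of the aryl group that also sets C4 (2,4-cis); because an exo adduct on the same oxadiene face would carry 2R, any trans isomer is removed before step 10. Regiochemistry follows from the polarisation of 13 (aryl ends on C2), the ring fusion is fixed because no phenol other than O1 is unprotected, and the prenyl alkene is outcompeted by the more nucleophilic styrene used in excess. Silyl rather than acetal protection takes away competing hydrogen-bond acceptors and excludes acid-induced acetal exchange between O5 and the new C4 hydroxyl.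

**Step 10**
Reactants: 15 (2S,4S)-5,7-bis[(tert-butyldimethylsilyl)oxy]-2-{4-[(tert-butyldimethylsilyl)oxy]phenyl}-8-methyl-6-(3-methylbut-2-en-1-yl)chroman-4-ol
Product: 16 (2S)-5,7-bis[(tert-butyldimethylsilyl)oxy]-2-{4-[(tert-butyldimethylsilyl)oxy]phenyl}-8-methyl-6-(3-methylbut-2-en-1-yl)chroman-4-one
Conditions: Dess–Martin periodinane, NaHCO3, CH2Cl2, 0 °C
Reagents that add atoms: none
Why: Dess–Martin oxidation of a secondary benzylic alcohol under buffered, base-free conditions, which should spare the trisubstituted alkene and the silyl ethers, suppress ionisation at C4, erase the C4 stereocentre and leave C2 untouched.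

**Step 11**
Reactants: 16 (2S)-5,7-bis[(tert-butyldimethylsilyl)oxy]-2-{4-[(tert-butyldimethylsilyl)oxy]phenyl}-8-methyl-6-(3-methylbut-2-en-1-yl)chroman-4-one
Product: 17 (2S)-5,7-dihydroxy-2-(4-hydroxyphenyl)-8-methyl-6-(3-methylbut-2-en-1-yl)chroman-4-one
Conditions: Et3N·3HF, THF, 0 °C → rt; pH 5–6 buffer work-up
Reagents that add atoms: none
Why: Fluoride-induced cleavage of three aryl silyl ethers in a weakly acidic medium, where neither a 4'-phenoxide nor a C3 enolate builds up, so the retro-oxa-Michael opening that would racemise C2 is avoided and the acidity stays too low to cyclise the prenyl group onto O5 or O7.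

**Compound list**

| No. | Name | SMILES | Role |
|---|---|---|---|
| 1 | 2,4,6-trihydroxytoluene | Cc1c(O)cc(O)cc1O | starting material |
| 2 | N,N-dimethyl(2,4,6-trihydroxy-3-methylbenzylidene)iminium chloride | C[N+](C)=Cc1c(O)cc(O)c(C)c1O.[Cl-] | intermediate |
| 3 | 2,4,6-trihydroxy-3-methylbenzaldehyde | Cc1c(O)cc(O)c(C=O)c1O | intermediate |
| 4 | 3-chloro-3-methylbut-1-yne | CC(C)(Cl)C#C | starting material |
| 5 | 2,6-dihydroxy-3-methyl-4-[(2-methylbut-3-yn-2-yl)oxy]benzaldehyde | C#CC(C)(C)Oc1cc(O)c(C=O)c(O)c1C | intermediate |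
| 6 | 6-[(tert-butyldimethylsilyl)oxy]-2-hydroxy-3-methyl-4-[(2-methylbut-3-yn-2-yl)oxy]benzaldehyde | C#CC(C)(C)Oc1cc(O[Si](C)(C)C(C)(C)C)c(C=O)c(O)c1C | intermediate |
| 7 | 6-[(tert-butyldimethylsilyl)oxy]-2-hydroxy-3-methyl-4-[(2-methylbut-3-en-2-yl)oxy]benzaldehyde | C=CC(C)(C)Oc1cc(O[Si](C)(C)C(C)(C)C)c(C=O)c(O)c1C | intermediate |
| 8 | ortho-dienone, 2-[(tert-butyldimethylsilyl)oxy]-6-hydroxy-5-methyl-3-(3-methylbut-2-en-1-yl)-4-oxocyclohexa-1,5-diene-1-carbaldehyde (transient, racemic at C6) | CC(C)=CCC1C(=O)C(C)=C(O)C(C=O)=C1O[Si](C)(C)C(C)(C)C | intermediate |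
| 9 | 6-[(tert-butyldimethylsilyl)oxy]-2,4-dihydroxy-3-methyl-5-(3-methylbut-2-en-1-yl)benzaldehyde | CC(C)=CCc1c(O)c(C)c(O)c(C=O)c1O[Si](C)(C)C(C)(C)C | intermediate |
| 10 | 4,6-bis[(tert-butyldimethylsilyl)oxy]-2-hydroxy-3-methyl-5-(3-methylbut-2-en-1-yl)benzaldehyde | CC(C)=CCc1c(O[Si](C)(C)C(C)(C)C)c(C)c(O)c(C=O)c1O[Si](C)(C)C(C)(C)C | intermediate |
| 11 | 4-acetoxystyrene | CC(=O)Oc1ccc(C=C)cc1 | starting material |
| 12 | 4-vinylphenol | C=Cc1ccc(O)cc1 | intermediate |
| 13 | tert-butyldimethyl(4-vinylphenoxy)silane | C=Cc1ccc(O[Si](C)(C)C(C)(C)C)cc1 | intermediate |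
| 14 | hydroxy ortho-quinone methide tautomer of 10, catalyst-bound (exocyclic C4a=C4 geometry labile through proton relay) | CC(C)=CCC1=C(O[Si](C)(C)C(C)(C)C)C(=CO)C(=O)C(C)=C1O[Si](C)(C)C(C)(C)C | intermediate |
| 15 | (2S,4S)-5,7-bis[(tert-butyldimethylsilyl)oxy]-2-{4-[(tert-butyldimethylsilyl)oxy]phenyl}-8-methyl-6-(3-methylbut-2-en-1-yl)chroman-4-ol | CC(C)=CCc1c(O[Si](C)(C)C(C)(C)C)c(C)c2c(c1O[Si](C)(C)C(C)(C)C)[C@@H](O)C[C@@H](c1ccc(O[Si](C)(C)C(C)(C)C)cc1)O2 | intermediate |
| 16 | (2S)-5,7-bis[(tert-butyldimethylsilyl)oxy]-2-{4-[(tert-butyldimethylsilyl)oxy]phenyl}-8-methyl-6-(3-methylbut-2-en-1-yl)chroman-4-one | CC(C)=CCc1c(O[Si](C)(C)C(C)(C)C)c(C)c2c(c1O[Si](C)(C)C(C)(C)C)C(=O)C[C@@H](c1ccc(O[Si](C)(C)C(C)(C)C)cc1)O2 | intermediate |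
| 17 | (2S)-5,7,4'-trihydroxy-8-methyl-6-prenylflavanone | CC(C)=CCc1c(O)c(C)c2c(c1O)C(=O)C[C@@H](c1ccc(O)cc1)O2 | target |

Total step count: 11. Longest linear sequence: 9 (steps 1–6 and 9–11).

**Steps most likely to fail**

**Step 9.**
- What may go wrong:
  - too little activation of the donor-rich aldehyde;
  - acid-induced ionisation of the product carbinol, followed by elimination or a second styrene addition;
  - cationic oligomerisation of the styrene;
  - poor facial or endo/exo selectivity, which would erode the purity at C2 after oxidation.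
- Fallback: it sets out from 10 and returns at 16, and it uses known chemistry only.
  - Addition of MeMgBr (excess, THF, −78 °C) to the aldehyde gives the benzylic alcohol 1-[4,6-bis(tert-butyldimethylsilyloxy)-2-hydroxy-3-methyl-5-prenylphenyl]ethan-1-ol F1.
  - Oxidation with MnO2 (CH2Cl2) gives the ortho-hydroxyacetophenone 1-[4,6-bis(tert-butyldimethylsilyloxy)-2-hydroxy-3-methyl-5-prenylphenyl]ethan-1-one F2.
  - Condensation with N,N-dimethylformamide dimethyl acetal (PhMe, 80 °C) gives the enaminone (E)-3-(dimethylamino)-1-[4,6-bis(tert-butyldimethylsilyloxy)-2-hydroxy-3-methyl-5-prenylphenyl]prop-2-en-1-one F3.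
  - Silica gel or catalytic TsOH in CH2Cl2 closes it to 5,7-bis(tert-butyldimethylsilyloxy)-8-methyl-6-prenyl-4H-chromen-4-one F4.
  - Base-free asymmetric conjugate addition of commercial 4-(tert-butyldimethylsilyloxy)phenylboronic acid under divalent palladium catalysis then gives 16. The conditions are Pd(OCOCF3)2, the t-BuPyOx ligand enantiomer that delivers 2S, NH4PF6, H2O, ClCH2CH2Cl, 60 °C. This is an established entry to enantioenriched flavanones from chromones.

**Step 3.**
- What may go wrong: incomplete discrimination between the two phenols that flank the formyl group.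
- Fallback: it sets out from 1 and returns at 9. The formyl group is introduced last, so O5 never has to be told from O1 next to a carbonyl.
  - One equivalent of TBSCl (imidazole, DMF, −20 °C) silylates the least hindered hydroxyl of 1, the one para to the methyl group. This gives the symmetric 5-(tert-butyldimethylsilyloxy)-2-methylbenzene-1,3-diol F5.
  - The two remaining hydroxyls of F5 are equivalent. Anhydrous copper-catalysed etherification with one equivalent of 4 (DBU, CuCl2, MeCN, 0 °C) therefore raises no site question and gives 5-(tert-butyldimethylsilyloxy)-2-methyl-3-[(2-methylbut-3-yn-2-yl)oxy]phenol F6.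
  - Semi-hydrogenation gives 5-(tert-butyldimethylsilyloxy)-2-methyl-3-[(2-methylbut-3-en-2-yl)oxy]phenol F7.
  - Claisen rearrangement gives 5-(tert-butyldimethylsilyloxy)-2-methyl-4-prenylbenzene-1,3-diol F8.
  - Magnesium-mediated ortho-formylation (MgCl2, Et3N, paraformaldehyde, THF, reflux) then finds a single open ring position, ortho to the future O1 phenol, and gives 9.

**Step 2.**
- What may go wrong: competing C-alkylation at C6, multiple O-alkylation of the triphenol, or sluggish conversion of the tertiary electrophile.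
- Fallback: it sets out from 3 and returns at 10. Ether formation and the sigmatropic shift are replaced by a cross-coupling.
  - Silylation of 3 with two equivalents of TBSCl (imidazole, DMF), which relies on the same steric bias as step 3, gives 4,6-bis(tert-butyldimethylsilyloxy)-2-hydroxy-3-methylbenzaldehyde F9.
  - N-Iodosuccinimide (CH2Cl2, 0 °C) iodinates the only open ring position, para to the free phenol, to give 4,6-bis(tert-butyldimethylsilyloxy)-2-hydroxy-5-iodo-3-methylbenzaldehyde F10.
  - Stille coupling with tributyl(3-methylbut-2-en-1-yl)stannane [Pd(PPh3)4, DMF, 80 °C] installs the linear prenyl group and gives 10.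

**Further compounds**

F1 | step 9 | 1-[4,6-bis(tert-butyldimethylsilyloxy)-2-hydroxy-3-methyl-5-prenylphenyl]ethan-1-ol (racemic) | CC(C)=CCc1c(O[Si](C)(C)C(C)(C)C)c(C)c(O)c(C(C)O)c1O[Si](C)(C)C(C)(C)C
F2 | step 9 | 1-[4,6-bis(tert-butyldimethylsilyloxy)-2-hydroxy-3-methyl-5-prenylphenyl]ethan-1-one | CC(C)=CCc1c(O[Si](C)(C)C(C)(C)C)c(C)c(O)c(C(C)=O)c1O[Si](C)(C)C(C)(C)C
F3 | step 9 | (E)-3-(dimethylamino)-1-[4,6-bis(tert-butyldimethylsilyloxy)-2-hydroxy-3-methyl-5-prenylphenyl]prop-2-en-1-one | CC(C)=CCc1c(O[Si](C)(C)C(C)(C)C)c(C)c(O)c(C(=O)/C=C/N(C)C)c1O[Si](C)(C)C(C)(C)C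
F4 | step 9 | 5,7-bis(tert-butyldimethylsilyloxy)-8-methyl-6-prenyl-4H-chromen-4-one | CC(C)=CCc1c(O[Si](C)(C)C(C)(C)C)c(C)c2occc(=O)c2c1O[Si](C)(C)C(C)(C)C
F5 | step 3 | 5-(tert-butyldimethylsilyloxy)-2-methylbenzene-1,3-diol | Cc1c(O)cc(O[Si](C)(C)C(C)(C)C)cc1O
F6 | step 3 | 5-(tert-butyldimethylsilyloxy)-2-methyl-3-[(2-methylbut-3-yn-2-yl)oxy]phenol | C#CC(C)(C)Oc1cc(O[Si](C)(C)C(C)(C)C)cc(O)c1C
F7 | step 3 | 5-(tert-butyldimethylsilyloxy)-2-methyl-3-[(2-methylbut-3-en-2-yl)oxy]phenol | C=CC(C)(C)Oc1cc(O[Si](C)(C)C(C)(C)C)cc(O)c1C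
F8 | step 3 | 5-(tert-butyldimethylsilyloxy)-2-methyl-4-prenylbenzene-1,3-diol | CC(C)=CCc1c(O)c(C)c(O)cc1O[Si](C)(C)C(C)(C)C
F9 | step 2 | 4,6-bis(tert-butyldimethylsilyloxy)-2-hydroxy-3-methylbenzaldehyde | Cc1c(O)c(C=O)c(O[Si](C)(C)C(C)(C)C)cc1O[Si](C)(C)C(C)(C)C
F10 | step 2 | 4,6-bis(tert-butyldimethylsilyloxy)-2-hydroxy-5-iodo-3-methylbenzaldehyde | Cc1c(O)c(C=O)c(O[Si](C)(C)C(C)(C)C)c(I)c1O[Si](C)(C)C(C)(C)C
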